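**Assumption:** the target has no stereocentre and is achiral, so the constitution alone defines it; it is made as the enol tautomer drawn in the given SMILES.

## Retrosynthetic overview

- The target comes from its tri-O-benzyl ether by hydrogenolysis. Both ArCH2–C(triketone) bonds are cut in one twofold palladium-catalysed benzylic substitution: a central bis(benzylic methyl carbonate) (fragment B) plus two molecules of butyrylfilicinic acid (fragment A).
- Fragment A: C-butyrylation of filicinic acid, whose six-membered triketone ring is closed by a Dieckmann-type cyclisation of methyl 2,2-dimethyl-3,5-dioxohexanoate (from methyl acetoacetate, iodomethane and acetaldehyde).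
- Fragment B: bis-carbonate from the diol, from the tri-O-benzyl diformyl phlorobutyrophenone, from phlorobutyrophenone, from phloroglucinol, itself made from resorcinol by iridium-catalysed C–H borylation and oxidation.
- Ring order: the gem-dimethyl triketone ring is the only ring built (step 4, made once, used twice). The aromatic ring is carried intact from resorcinol, and the coupling forms no ring.

## Route

### Fragment A: butyrylfilicinic acid

**Step 1**
Reactants: 1 methyl acetoacetate (methyl 3-oxobutanoate)
Product: 2 methyl 2,2-dimethyl-3-oxobutanoate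
Conditions: MeI (2.6 equiv), K2CO3 (3 equiv), DMSO, 25 °C, 16 h
Reagents that add atoms: iodomethane, CI
Why: Twofold C-alkylation of the β-keto ester enolate (acetoacetic ester alkylation) installs the gem-dimethyl group and leaves the methyl ketone as the only enolisable site for the later steps.

**Step 2**
Reactants: 2 methyl 2,2-dimethyl-3-oxobutanoate; 3 acetaldehyde
Product: 4 methyl 5-hydroxy-2,2-dimethyl-3-oxohexanoate (racemic at C5)
Conditions: LiN(iPr)2 (1.05 equiv), THF, −78 °C; then 3 (1.3 equiv), −78 °C; AcOH quench
Reagents that add atoms: none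
Why: Directed aldol addition of the kinetic lithium enolate of the methyl ketone to acetaldehyde; the new carbinol centre is racemic and is erased in step 3.

**Step 3**
Reactants: 4 methyl 5-hydroxy-2,2-dimethyl-3-oxohexanoate
Product: 5 methyl 2,2-dimethyl-3,5-dioxohexanoate
Conditions: IBX (2-iodoxybenzoic acid, 2 equiv), EtOAc, 77 °C
Reagents that add atoms: none
Why: IBX oxidation of a β-hydroxy ketone to the β-diketone is a dependable reaction that avoids over-oxidation and C–C cleavage.

**Step 4**
Reactants: 5 methyl 2,2-dimethyl-3,5-dioxohexanoate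
Product: 6 filicinic acid (3,5-dihydroxy-4,4-dimethylcyclohexa-2,5-dien-1-one)
Conditions: LiN(iPr)2 (2.4 equiv), THF (0.05 M), −78 → 25 °C; then 1 M HCl
Reagents that add atoms: none
Why: Dieckmann-type (intramolecular Claisen) cyclisation in which the terminal carbanion of the β-diketone dianion attacks the non-enolisable ester, helped by the gem-dimethyl (Thorpe–Ingold) effect, and the acidic triketone is held as its salt until work-up.

**Step 5**
Reactants: 6 filicinic acid; 7 butanoyl chloride
Product: 8 butyrylfilicinic acid (2-butanoyl-3,5-dihydroxy-4,4-dimethylcyclohexa-2,5-dien-1-one)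
Conditions: 7 (1.05 equiv), AlCl3 (3 equiv), PhNO2/CH2Cl2, 0 → 45 °C; ice/HCl
Reagents that add atoms: none
Why: Friedel–Crafts-type C-acylation of the enolised triketone at one of its two equivalent ring CH positions, after which the acyl group deactivates the ring against a second acylation.

### Fragment B: central bis(benzylic carbonate)

**Step 6**
Reactants: 9 resorcinol (benzene-1,3-diol)
Product: 10 1,3-bis(trimethylsilyloxy)benzene
Conditions: HMDS (1.2 equiv), TMSCl (1 mol %), neat, 110 °C; distil
Reagents that add atoms: hexamethyldisilazane, C[Si](C)(C)N[Si](C)(C)C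
Why: O-Silylation of both phenols gives a base-free bis(silyl ether) in which C5 is the only C–H bond without an ortho substituent.

**Step 7**
Reactants: 10 1,3-bis(trimethylsilyloxy)benzene
Product: 12 phloroglucinol (benzene-1,3,5-triol), via 3,5-bis(trimethylsilyloxy)phenylboronic acid pinacol ester 11 (not isolated)
Conditions: HBpin (1.5 equiv), [Ir(OMe)(cod)]2 (1.5 mol %), 4,4′-di-tert-butyl-2,2′-bipyridine (3 mol %), THF, 60 °C; evaporate; then KHSO5 (as the triple salt 2KHSO5·KHSO4·K2SO4), acetone/H2O, 25 °C; then 1 M HCl
Reagents that add atoms: potassium peroxymonosulfate KHSO5, [K+].OOS(=O)(=O)[O-] (the new phenol oxygen); pinacolborane, B1OC(C)(C)C(C)(C)O1 (the boryl group of 11 only)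
Why: Sterically controlled iridium-catalysed aromatic C–H borylation takes place at C5, and the one-pot oxidation of the aryl boronate (boron-to-oxygen 1,2-shift) in aqueous acid also cleaves the labile aryl silyl ethers.

**Step 8**
Reactants: 12 phloroglucinol; 7 butanoyl chloride
Product: 13 phlorobutyrophenone (1-(2,4,6-trihydroxyphenyl)butan-1-one)
Conditions: 7 (1.0 equiv), AlCl3 (4 equiv), PhNO2/CH2Cl2, 25 → 50 °C; ice/HCl
Reagents that add atoms: none
Why: Friedel–Crafts acylation of the symmetric, very electron-rich arene gives a single regioisomer, and the chelated ketone slows further acylation.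

**Step 9**
Reactants: 13 phlorobutyrophenone
Product: 15 5-butanoyl-2,4,6-trihydroxybenzene-1,3-dicarbaldehyde, via bis(dimethyliminium) dichloride 14 (not isolated)
Conditions: POCl3 (2.6 equiv), DMF (6 equiv), EtOAc, 0 → 25 °C; then H2O, 60 °C
Reagents that add atoms: N,N-dimethylformamide, CN(C)C=O (the formyl carbons and the Me2N=CH groups of 14); water, O (the formyl oxygens)
Why: Twofold Vilsmeier–Haack formylation at the two remaining ring positions, each still activated by three hydroxyl groups, followed by hydrolysis of the bis-iminium salt.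

**Step 10**
Reactants: 15 5-butanoyl-2,4,6-trihydroxybenzene-1,3-dicarbaldehyde
Product: 16 2,4,6-tris(benzyloxy)-5-butanoylbenzene-1,3-dicarbaldehyde
Conditions: BnBr (3.6 equiv), K2CO3 (4.5 equiv), DMF, 60 °C
Reagents that add atoms: benzyl bromide, BrCc1ccccc1
Why: Williamson etherification of the three acidic phenols in a dipolar aprotic solvent favours O-alkylation, and the benzyl ethers block o-quinone methide formation and come off by neutral hydrogenolysis at the end.

**Step 11**
Reactants: 16 2,4,6-tris(benzyloxy)-5-butanoylbenzene-1,3-dicarbaldehyde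
Product: 17 1-[2,4,6-tris(benzyloxy)-3,5-bis(hydroxymethyl)phenyl]butan-1-one
Conditions: NaBH4 (1.0 equiv), THF/MeOH 4:1, −30 °C; aq NH4Cl
Reagents that add atoms: none
Why: Chemoselective borohydride reduction, because the aldehydes react far faster than the aryl ketone, which is twisted out of conjugation and shielded by two ortho benzyloxy groups.

**Step 12**
Reactants: 17 1-[2,4,6-tris(benzyloxy)-3,5-bis(hydroxymethyl)phenyl]butan-1-one
Product: 18 [2,4,6-tris(benzyloxy)-5-butanoyl-1,3-phenylene]bis(methylene) bis(methyl carbonate)
Conditions: ClCO2Me (3 equiv), pyridine (5 equiv), DMAP (5 mol %), CH2Cl2, 0 °C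
Reagents that add atoms: methyl chloroformate, COC(Cl)=O
Why: DMAP-catalysed O-acylation of the two primary benzylic alcohols gives the methyl carbonates that serve as leaving group and internal base source for the palladium step.

### Coupling and deprotection

**Step 13**
Reactants: 18 central bis(methyl carbonate); 8 butyrylfilicinic acid (2.5 equiv)
Product: 19 6,6′-{[2,4,6-tris(benzyloxy)-5-butanoyl-1,3-phenylene]bis(methylene)}bis(2-butanoyl-3,5-dihydroxy-4,4-dimethylcyclohexa-2,5-dien-1-one) (tri-O-benzyl ether of the target)
Conditions: Pd(η3-C3H5)(η5-C5H5) (5 mol %), DPEphos (6 mol %), DMSO, 70 °C, no added base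
Reagents that add atoms: none
Why: Proposed new method: a twofold palladium-catalysed benzylic substitution (Tsuji–Trost-type benzylation) in which zerovalent palladium/DPEphos ionises each ortho,ortho′-dialkoxy benzylic methyl carbonate to a cationic η3-benzylpalladium complex, the methyl carbonate anion loses CO2 to give methoxide that deprotonates 8, and the soft triketone enolate attacks the benzylic carbon from outside the metal through its only ring CH carbon to form both ArCH2–C bonds on the same arene; the closest known reaction type is the palladium-catalysed benzylation of malonates and simple 1,3-diketones with mono-benzylic carbonates, not yet shown for a hexasubstituted bis(benzylic) electrophile or for 2-acylcyclohexane-1,3,5-triones.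

**Step 14**
Reactants: 19 tri-O-benzyl ether of the target
Product: 20 target, 6,6′-[(5-butanoyl-2,4,6-trihydroxy-1,3-phenylene)bis(methylene)]bis(2-butanoyl-3,5-dihydroxy-4,4-dimethylcyclohexa-2,5-dien-1-one)
Conditions: H2 (1 atm), Pd/C (10 wt % Pd on carbon), EtOAc/MeOH, 25 °C
Reagents that add atoms: none
Why: Hydrogenolysis of the three benzyl aryl ethers under neutral conditions, which the enolised triketones, the chelated aryl ketone and the ArCH2–C bridges withstand.

## Compound list

1 | methyl acetoacetate (methyl 3-oxobutanoate) | COC(=O)CC(C)=O | starting material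
2 | methyl 2,2-dimethyl-3-oxobutanoate | COC(=O)C(C)(C)C(C)=O | intermediate
3 | acetaldehyde | CC=O | starting material
4 | methyl 5-hydroxy-2,2-dimethyl-3-oxohexanoate (racemic) | COC(=O)C(C)(C)C(=O)CC(C)O | intermediate
5 | methyl 2,2-dimethyl-3,5-dioxohexanoate | COC(=O)C(C)(C)C(=O)CC(C)=O | intermediate
6 | filicinic acid (3,5-dihydroxy-4,4-dimethylcyclohexa-2,5-dien-1-one) | CC1(C)C(O)=CC(=O)C=C1O | intermediate
7 | butanoyl chloride | CCCC(Cl)=O | starting material
8 | butyrylfilicinic acid (2-butanoyl-3,5-dihydroxy-4,4-dimethylcyclohexa-2,5-dien-1-one) | CCCC(=O)C1=C(O)C(C)(C)C(O)=CC1=O | intermediate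
9 | resorcinol (benzene-1,3-diol) | Oc1cccc(O)c1 | starting material
10 | 1,3-bis(trimethylsilyloxy)benzene | C[Si](C)(C)Oc1cccc(O[Si](C)(C)C)c1 | intermediate
11 | 3,5-bis(trimethylsilyloxy)phenylboronic acid pinacol ester | C[Si](C)(C)Oc1cc(O[Si](C)(C)C)cc(B2OC(C)(C)C(C)(C)O2)c1 | intermediate (not isolated)
12 | phloroglucinol (benzene-1,3,5-triol) | Oc1cc(O)cc(O)c1 | intermediate
13 | phlorobutyrophenone (1-(2,4,6-trihydroxyphenyl)butan-1-one) | CCCC(=O)c1c(O)cc(O)cc1O | intermediate
14 | bis(dimethyliminium) dichloride of the diformyl compound | CCCC(=O)c1c(O)c(C=[N+](C)C)c(O)c(C=[N+](C)C)c1O.[Cl-].[Cl-] | intermediate (not isolated)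
15 | 5-butanoyl-2,4,6-trihydroxybenzene-1,3-dicarbaldehyde | CCCC(=O)c1c(O)c(C=O)c(O)c(C=O)c1O | intermediate
16 | 2,4,6-tris(benzyloxy)-5-butanoylbenzene-1,3-dicarbaldehyde | CCCC(=O)c1c(OCc2ccccc2)c(C=O)c(OCc3ccccc3)c(C=O)c1OCc4ccccc4 | intermediate
17 | 1-[2,4,6-tris(benzyloxy)-3,5-bis(hydroxymethyl)phenyl]butan-1-one | CCCC(=O)c1c(OCc2ccccc2)c(CO)c(OCc3ccccc3)c(CO)c1OCc4ccccc4 | intermediate
18 | [2,4,6-tris(benzyloxy)-5-butanoyl-1,3-phenylene]bis(methylene) bis(methyl carbonate) | CCCC(=O)c1c(OCc2ccccc2)c(COC(=O)OC)c(OCc3ccccc3)c(COC(=O)OC)c1OCc4ccccc4 | intermediate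
19 | tri-O-benzyl ether of the target | CCCC(=O)C1=C(O)C(C)(C)C(O)=C(Cc2c(OCc3ccccc3)c(CC4=C(O)C(C)(C)C(O)=C(C(=O)CCC)C4=O)c(OCc5ccccc5)c(C(=O)CCC)c2OCc6ccccc6)C1=O | intermediate
20 | target (CNP0287270.0) | CCCC(=O)C1=C(O)C(C)(C)C(O)=C(Cc2c(O)c(CC3=C(O)C(C)(C)C(O)=C(C(=O)CCC)C3=O)c(O)c(C(=O)CCC)c2O)C1=O | target

## Step count

- Total step count: 14.
- Longest linear sequence: 9 steps (steps 6 to 14, from resorcinol 9 to target 20). The other branch is steps 1 to 5, joining at step 13.

## Steps most likely to fail, with fallbacks

**Step 13 (the proposed twofold palladium benzylation).** The benzylic carbons are each flanked by two ortho benzyloxy groups, so ionisation to the η3-benzyl complex may be slow. O-alkylation or double alkylation of 8 could also compete. The fallback uses known chemistry and sets out from dialdehyde 16 together with 8, so steps 11 and 12 are skipped. It is the organocatalytic three-component reductive alkylation of a cyclic 1,3-dione: 16, 8 (2.2 equiv), Hantzsch ester (diethyl 2,6-dimethyl-1,4-dihydropyridine-3,5-dicarboxylate, 2.4 equiv) and L-proline (20 mol %) in CH2Cl2 at 25 °C. Knoevenagel condensation gives the bis(alkylidene triketone) F1, which is reduced in the same flask by conjugate hydride transfer. The route is rejoined at 19, before step 14.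

**Step 4 (Dieckmann-type closure of the triketone ring).** The chelated diketone dianion must reach a non-chelated rotamer to cyclise, and intermolecular Claisen condensation can compete. The fallback sets out from phlorobutyrophenone 13 of the other branch and uses the classical dearomatising geminal C-methylation (MeI 2.2 equiv, NaOMe 3 equiv, MeOH, 0 → 25 °C). This gives butyrylfilicinic acid directly, so the route is rejoined at 8 and steps 1 to 5 are not needed. The cost is that both fragments then draw on 13. No new compound arises on this way (F0).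

**Step 10 (threefold O-benzylation).** All three hydroxyl groups are hydrogen-bonded to carbonyls, and the delocalised phenoxide may be C-benzylated with loss of aromaticity. The fallback sets out from 15 and changes the protecting-group class to methoxymethyl ethers, put on with a hard electrophile that alkylates on oxygen. MOMCl and iPr2NEt in CH2Cl2 give the tris(methoxymethyl) dialdehyde F2. NaBH4 in THF/MeOH at −30 °C gives the diol F3. ClCO2Me, pyridine and DMAP give the bis(methyl carbonate) F4. The coupling of step 13 with 8 gives the tris(methoxymethyl) ether of the target F5. Finally 3 M HCl in MeOH at 25 °C cleaves the three acetals, and the route comes back at target 20.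

## Further compounds

F1 | step 13 | bis(alkylidene triketone) Knoevenagel adduct of 16 with two molecules of 8 | CCCC(=O)C1=C(O)C(C)(C)C(=O)C(=Cc2c(OCc3ccccc3)c(C=C4C(=O)C(C(=O)CCC)=C(O)C(C)(C)C4=O)c(OCc5ccccc5)c(C(=O)CCC)c2OCc6ccccc6)C1=O
F0 | step 4 | none | none
F2 | step 10 | 5-butanoyl-2,4,6-tris(methoxymethoxy)benzene-1,3-dicarbaldehyde | CCCC(=O)c1c(OCOC)c(C=O)c(OCOC)c(C=O)c1OCOC
F3 | step 10 | 1-[3,5-bis(hydroxymethyl)-2,4,6-tris(methoxymethoxy)phenyl]butan-1-one | CCCC(=O)c1c(OCOC)c(CO)c(OCOC)c(CO)c1OCOC
F4 | step 10 | [5-butanoyl-2,4,6-tris(methoxymethoxy)-1,3-phenylene]bis(methylene) bis(methyl carbonate) | CCCC(=O)c1c(OCOC)c(COC(=O)OC)c(OCOC)c(COC(=O)OC)c1OCOC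
F5 | step 10 | tris(methoxymethyl) ether of the target | CCCC(=O)C1=C(O)C(C)(C)C(O)=C(Cc2c(OCOC)c(CC3=C(O)C(C)(C)C(O)=C(C(=O)CCC)C3=O)c(OCOC)c(C(=O)CCC)c2OCOC)C1=O
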